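**Plan**

- Retrosynthesis: the C3–O ester bond is cut first, giving a trans-3-hydroxy-2,3-dihydrobenzofuran and the Z side-chain acid. C3–OH is traced back to C3–B, the isopropenyl C=CH2 to a C2 acetyl C=O, and the C5 acetyl to C5–Br. Removing the C3–B and C2–H bonds then gives a flat 2-acetylbenzofuran, which is cut at O1–C2 and C2=C3 into a salicylaldehyde and chloroacetone.
- Enabling feature: in benzofuran numbering the two stereocentres are C2 and C3 of the furan ring. C3 carries a heteroatom and C2 a carbon group that can stand at the ketone oxidation level, so both map onto the C2=C3 bond of an achiral 2-acylbenzofuran, in which C3 is the β-carbon of the O=C–C2=C3 unit.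
- Forward order: the furan ring is closed first and is the only ring made. It is then dearomatised by adding boron to C3 and hydrogen to C2. Stille coupling (masked 5-acetyl), methylenation of the 2-acetyl group and C–B oxidation follow.
- The side-chain acid is built separately from but-2-yn-1-ol and joined last by acylation of O3.
- Stereochemistry: C3 comes from ligand-controlled delivery of a copper boryl, C2 from equilibration to trans next to the ketone, and C–B becomes C–O with retention. The Z alkene comes from a trans-hydrostannation whose geometry is carried through with retention.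

Key step: step 2

Assumption: the bromosalicylaldehyde is taken as a catalogue compound, and the antipode of the bisphosphine that gives the (3S) boronate must be identified in the first runs; both antipodes of QuinoxP* are equally available.

**Route**

Step 1
Reactants: 1 5-bromo-2-hydroxy-4-methoxybenzaldehyde; 2 chloroacetone
Product: 5 2-acetyl-5-bromo-6-methoxybenzofuran, via aryloxyacetone 3 (not isolated), via cyclic aldol 4 (not isolated)
Conditions: K2CO3 (2.5 equiv), DMF, 80 °C
Reagents that add atoms: none
Why: Rap–Stoermer benzofuran synthesis, in which the phenoxide of 1 is O-alkylated by the α-chloroketone, the ketone enolate of 3 closes onto the ortho aldehyde (intramolecular aldol) and aldol 4 dehydrates because the product is aromatic, so no stereocentre remains.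

Step 2
Reactants: 5 2-acetyl-5-bromo-6-methoxybenzofuran; 6 bis(pinacolato)diboron
Product: 8 trans boronate 1-[(2S,3S)-5-bromo-6-methoxy-3-(4,4,5,5-tetramethyl-1,3,2-dioxaborolan-2-yl)-2,3-dihydro-1-benzofuran-2-yl]ethan-1-one, via cis epimer 7 (not isolated)
Conditions: CuCl (5 mol%), QuinoxP* (6 mol%, whichever enantiomer gives the (3S) boronate), NaOtBu (10 mol%), B2pin2 (1.3 equiv), MeOH (2 equiv), THF, 0 °C to rt; then DBU (0.2 equiv), rt
Reagents that add atoms: none
Why: Proposed new method: CuCl, NaOtBu and the bisphosphine give a ligated copper tert-butoxide that undergoes σ-bond metathesis with B2pin2 to a copper boryl, which adds across C2=C3 of 5 with boron at C3 (the β-carbon of the O=C–C2=C3 acceptor) and breaks the furan aromaticity, after which methanol protonates the O-bound copper enolate at C2 and returns copper methoxide to the cycle. The closest known reaction type is the copper-catalysed enantioselective β-borylation of enones together with its dearomative version on indole-2-carboxylates; a 2-acylbenzofuran has not been used, but its furan ring has less aromatic stabilisation to lose than the pyrrole ring of an indole and a ketone is a stronger acceptor than an ester. No ring is closed in this step. C3 is set by the chiral ligand, which selects the face of the flat heteroarene that receives boron, and C2 is set under thermodynamic control, because it is α to the ketone and the DBU finish equilibrates any cis epimer 7 to the trans isomer with acetyl and boryl on opposite faces. The step needs 1,4-borylation instead of 1,2-addition to the ketone and no borylation of the aryl bromide, which the soft phosphine-ligated copper boryl and the merely catalytic amount of alkoxide should secure. Ring opening by boron–oxygen elimination is not expected, because the C3–B and C2–O1 bonds of the five-membered ring cannot become periplanar.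

Step 3
Reactants: 8 trans boronate (2S,3S)
Product: 9 1-[(2S,3S)-5-(1-ethoxyethenyl)-6-methoxy-3-(4,4,5,5-tetramethyl-1,3,2-dioxaborolan-2-yl)-2,3-dihydro-1-benzofuran-2-yl]ethan-1-one
Conditions: tributyl(1-ethoxyvinyl)stannane (1.3 equiv), PdCl2(PPh3)2 (5 mol%), toluene, 95 °C; aq. KF work-up; chromatography on Et3N-deactivated silica
Reagents that add atoms: tributyl(1-ethoxyvinyl)stannane, CCCC[Sn](CCCC)(CCCC)C(=C)OCC
Why: Stille coupling of the aryl bromide under neutral, base-free conditions in which a secondary alkyl pinacol boronate does not transmetalate; it is placed here so that zerovalent palladium never meets the allylic aryl ether formed in step 4, and the enol ether is kept as a masked acetyl group so that 9 holds a single ketone.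

Step 4
Reactants: 9 enol ether ketone (2S,3S)
Product: 11 1-[(2S,3S)-6-methoxy-2-(prop-1-en-2-yl)-3-(4,4,5,5-tetramethyl-1,3,2-dioxaborolan-2-yl)-2,3-dihydro-1-benzofuran-5-yl]ethan-1-one, via enol ether diene 10 (not isolated)
Conditions: Cp2TiMe2 (2.5 equiv), toluene/THF, 65 °C, dark; then 1 M aq. HCl, THF, 0 °C to rt
Reagents that add atoms: dimethyltitanocene Cp2TiMe2, C[Ti](C)(C1C=CC=C1)C1C=CC=C1 (rings drawn σ-bonded); water, O
Why: Petasis methylenation, in which Cp2TiMe2 loses methane to give Cp2Ti=CH2 that converts the only C=O group into C=CH2 through an oxatitanacyclobutane without base (no epimerisation at C2) and leaves the pinacol boronate and the aryl enol ether (the kind of product this reagent itself makes from esters) untouched, after which dilute acid hydrolyses the enol ether of 10 to the aryl methyl ketone much faster than it affects the isopropenyl group or the C–B bond.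

Step 5
Reactants: 11 isopropenyl boronate (2S,3S)
Product: 12 1-[(2R,3S)-3-hydroxy-6-methoxy-2-(prop-1-en-2-yl)-2,3-dihydro-1-benzofuran-5-yl]ethan-1-one (trans alcohol)
Conditions: NaBO3·4H2O (4 equiv), THF/H2O (1:1), rt
Reagents that add atoms: sodium perborate NaBO3, [Na+].[O-]OB=O
Why: Boronate oxidation, in which the peroxide oxygen adds to boron and C3 migrates from boron to oxygen with retention, so the trans arrangement is carried over unchanged (the C2 descriptor changes from S to R only because C3 now outranks the isopropenyl carbon), while the mildly basic medium spares the aryl ketone and the ionisable benzylic alcohol.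

Step 6
Reactants: 13 but-2-yn-1-ol
Product: 14 (2Z)-2-(tributylstannyl)but-2-en-1-ol
Conditions: Bu3SnH (1.1 equiv), [Cp*RuCl]4 (1.5 mol%), CH2Cl2, rt
Reagents that add atoms: tributyltin hydride, CCCC[SnH](CCCC)CCCC
Why: Hydroxyl-directed ruthenium-catalysed trans-hydrostannation, in which hydrogen bonding of the propargylic OH to the Ru–Cl unit steers tin to the proximal alkyne carbon and H and Sn add to opposite faces, which places CH3 cis to tin.

Step 7
Reactants: 14 (2Z)-2-(tributylstannyl)but-2-en-1-ol
Product: 15 (2Z)-2-iodobut-2-en-1-ol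
Conditions: I2 (1.05 equiv), CH2Cl2, 0 °C; aq. Na2S2O3 then KF work-up
Reagents that add atoms: iodine, [I][I]
Why: Iododestannylation, an electrophilic ipso substitution of the C–Sn bond that proceeds with retention of alkene geometry.

Step 8
Reactants: 15 (2Z)-2-iodobut-2-en-1-ol
Product: 16 methyl (2Z)-2-(hydroxymethyl)but-2-enoate
Conditions: PdCl2(PPh3)2 (3 mol%), CO (1 atm), Et3N (2 equiv), MeOH, 50 °C
Reagents that add atoms: carbon monoxide, [C-]#[O+]; methanol, CO
Why: Palladium-catalysed methoxycarbonylation (oxidative addition of the alkenyl iodide to zerovalent palladium with retention, CO insertion, methanolysis of the acylpalladium), so the ester carbon takes the place of iodine cis to CH3.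

Step 9
Reactants: 16 methyl (2Z)-2-(hydroxymethyl)but-2-enoate
Product: 17 (2Z)-2-(hydroxymethyl)but-2-enoic acid
Conditions: LiOH·H2O (2 equiv), THF/H2O (3:1), 0 °C to rt; then 1 M HCl to pH 2
Reagents that add atoms: lithium hydroxide, [Li+].[OH-]
Why: Saponification at or below room temperature, mild enough not to isomerise the trisubstituted Z-enoate.

Step 10
Reactants: 17 (2Z)-2-(hydroxymethyl)but-2-enoic acid
Product: 19 (2Z)-2-[(acetyloxy)methyl]but-2-enoic acid, via acetic mixed anhydride 18 (not isolated)
Conditions: Ac2O (2.5 equiv), pyridine, CH2Cl2, 0 °C to rt; then H2O, rt; dilute HCl work-up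
Reagents that add atoms: acetic anhydride, CC(=O)OC(C)=O
Why: Acetylation of the primary allylic alcohol without DMAP (which could displace the new allylic acetate in an SN2′ sense); the carboxyl group is acetylated too, giving mixed anhydride 18, which water cleaves at its acetyl carbonyl during the quench to return the free acid.

Step 11
Reactants: 19 (2Z)-2-[(acetyloxy)methyl]but-2-enoic acid; 12 trans alcohol (2R,3S)
Product: 21 (2R,3S)-5-acetyl-6-methoxy-2-(prop-1-en-2-yl)-2,3-dihydro-1-benzofuran-3-yl (2Z)-2-[(acetyloxy)methyl]but-2-enoate, via Yamaguchi mixed anhydride 20 (not isolated)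
Conditions: 19 (1.5 equiv), 2,4,6-trichlorobenzoyl chloride (1.5 equiv), Et3N (3 equiv), toluene, rt; then 12, toluene, 60 °C (no DMAP)
Reagents that add atoms: none
Why: Yamaguchi esterification, in which the hindered 2,6-dichloroaroyl carbonyl of 20 directs the secondary alcohol to the enoyl carbonyl; it is run thermally without a nucleophilic pyridine catalyst, as is usual for angelate-type Z-acids, because such a catalyst could add to the β-carbon (Z to E) or displace the allylic acetate, and O-acylation leaves the C3–O bond and both stereocentres untouched.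

**Compound list**

1 | 5-bromo-2-hydroxy-4-methoxybenzaldehyde | O=Cc1cc(Br)c(OC)cc1O | starting material
2 | chloroacetone | CC(=O)CCl | starting material
3 | 5-bromo-4-methoxy-2-(2-oxopropoxy)benzaldehyde | CC(=O)COc1cc(OC)c(Br)cc1C=O | intermediate (not isolated)
4 | 1-(5-bromo-3-hydroxy-6-methoxy-2,3-dihydro-1-benzofuran-2-yl)ethan-1-one, mixture of stereoisomers | CC(=O)C1Oc2cc(OC)c(Br)cc2C1O | intermediate (not isolated)
5 | 1-(5-bromo-6-methoxy-1-benzofuran-2-yl)ethan-1-one | CC(=O)c1cc2cc(Br)c(OC)cc2o1 | intermediate
6 | bis(pinacolato)diboron | CC1(C)OB(OC1(C)C)B1OC(C)(C)C(C)(C)O1 | starting material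
7 | 1-[(2R,3S)-5-bromo-6-methoxy-3-(4,4,5,5-tetramethyl-1,3,2-dioxaborolan-2-yl)-2,3-dihydro-1-benzofuran-2-yl]ethan-1-one (cis) | CC(=O)[C@@H]1Oc2cc(OC)c(Br)cc2[C@@H]1B3OC(C)(C)C(C)(C)O3 | intermediate (not isolated)
8 | 1-[(2S,3S)-5-bromo-6-methoxy-3-(4,4,5,5-tetramethyl-1,3,2-dioxaborolan-2-yl)-2,3-dihydro-1-benzofuran-2-yl]ethan-1-one (trans) | CC(=O)[C@H]1Oc2cc(OC)c(Br)cc2[C@@H]1B3OC(C)(C)C(C)(C)O3 | intermediate
9 | 1-[(2S,3S)-5-(1-ethoxyethenyl)-6-methoxy-3-(4,4,5,5-tetramethyl-1,3,2-dioxaborolan-2-yl)-2,3-dihydro-1-benzofuran-2-yl]ethan-1-one | CC(=O)[C@H]1Oc2cc(OC)c(C(=C)OCC)cc2[C@@H]1B3OC(C)(C)C(C)(C)O3 | intermediate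
10 | 2-[(2S,3S)-5-(1-ethoxyethenyl)-6-methoxy-2-(prop-1-en-2-yl)-2,3-dihydro-1-benzofuran-3-yl]-4,4,5,5-tetramethyl-1,3,2-dioxaborolane | C=C(C)[C@H]1Oc2cc(OC)c(C(=C)OCC)cc2[C@@H]1B3OC(C)(C)C(C)(C)O3 | intermediate (not isolated)
11 | 1-[(2S,3S)-6-methoxy-2-(prop-1-en-2-yl)-3-(4,4,5,5-tetramethyl-1,3,2-dioxaborolan-2-yl)-2,3-dihydro-1-benzofuran-5-yl]ethan-1-one | C=C(C)[C@H]1Oc2cc(OC)c(C(C)=O)cc2[C@@H]1B3OC(C)(C)C(C)(C)O3 | intermediate
12 | 1-[(2R,3S)-3-hydroxy-6-methoxy-2-(prop-1-en-2-yl)-2,3-dihydro-1-benzofuran-5-yl]ethan-1-one | C=C(C)[C@H]1Oc2cc(OC)c(C(C)=O)cc2[C@@H]1O | intermediate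
13 | but-2-yn-1-ol | CC#CCO | starting material
14 | (2Z)-2-(tributylstannyl)but-2-en-1-ol | C/C=C(/CO)[Sn](CCCC)(CCCC)CCCC | intermediate
15 | (2Z)-2-iodobut-2-en-1-ol | C/C=C(/CO)I | intermediate
16 | methyl (2Z)-2-(hydroxymethyl)but-2-enoate | C/C=C(/CO)C(=O)OC | intermediate
17 | (2Z)-2-(hydroxymethyl)but-2-enoic acid | C/C=C(/CO)C(=O)O | intermediate
18 | acetic (2Z)-2-[(acetyloxy)methyl]but-2-enoic anhydride | C/C=C(/COC(C)=O)C(=O)OC(C)=O | intermediate (not isolated)
19 | (2Z)-2-[(acetyloxy)methyl]but-2-enoic acid | C/C=C(/COC(C)=O)C(=O)O | intermediate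
20 | (2Z)-2-[(acetyloxy)methyl]but-2-enoic 2,4,6-trichlorobenzoic anhydride | C/C=C(/COC(C)=O)C(=O)OC(=O)c1c(Cl)cc(Cl)cc1Cl | intermediate (not isolated)
21 | (2R,3S)-5-acetyl-6-methoxy-2-(prop-1-en-2-yl)-2,3-dihydro-1-benzofuran-3-yl (2Z)-2-[(acetyloxy)methyl]but-2-enoate | C=C(C)[C@H]1Oc2cc(OC)c(C(C)=O)cc2[C@@H]1OC(=O)/C(=C\C)COC(C)=O | target

**Step count**

Total: 11 steps. Longest linear sequence: 6 steps (steps 1–5 then 11; the side-chain branch, steps 6–10 then 11, is equally long).

**Steps most likely to fail**

1. Step 2 (proposed new method).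
   - What may go wrong: the copper boryl may not overcome the furan aromaticity (no conversion, or 1,2-addition to the carbonyl), the facial selectivity at C3 may be poor, or alkoxide activation of boron may open the ring by boron–oxygen elimination.
   - Fallback, by known reaction types, setting out from 1 and coming back at 12:
     - Silylation of 1 (TBSCl, imidazole, DMF) should give 5-bromo-2-[(tert-butyldimethylsilyl)oxy]-4-methoxybenzaldehyde F1.
     - Horner–Wadsworth–Emmons olefination with the lithium anion of diethyl (2-methylallyl)phosphonate (n-BuLi, THF, −78 °C to rt) should give the E diene tert-butyl{4-bromo-5-methoxy-2-[(1E)-3-methylbuta-1,3-dien-1-yl]phenoxy}dimethylsilane F2.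
     - Shi epoxidation with the L-sorbose-derived antipode of the usual fructose-derived ketone (KHSO5 as Oxone, K2CO3 buffer, MeCN/dimethoxymethane/H2O, 0 °C) is expected to oxidise only the trans-disubstituted styrenic double bond, giving (2S,3S)-2-{5-bromo-2-[(tert-butyldimethylsilyl)oxy]-4-methoxyphenyl}-3-(prop-1-en-2-yl)oxirane F3.
     - TBAF in THF frees the phenoxide, which should open the vinyl epoxide at its allylic carbon with inversion to give the trans alcohol (2R,3S)-5-bromo-6-methoxy-2-(prop-1-en-2-yl)-2,3-dihydro-1-benzofuran-3-ol F4.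
     - Stille coupling with tributyl(1-ethoxyvinyl)stannane (Pd(P(t-Bu)3)2, CsF, dioxane, rt to 40 °C, kept mild so that zerovalent palladium does not ionise the allylic aryl ether) should give (2R,3S)-5-(1-ethoxyethenyl)-6-methoxy-2-(prop-1-en-2-yl)-2,3-dihydro-1-benzofuran-3-ol F5, which aqueous oxalic acid in THF at 0 °C hydrolyses to 12.

2. Step 4.
   - What may go wrong: the titanium methylidene may enolise the α-aryloxy ketone instead of methylenating it, titanium Lewis acidity may trigger loss of the boronate with ring opening, or premature hydrolysis of the enol ether may lead to methylenation of the aryl ketone as well.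
   - Fallback, setting out from 9 and coming back at 10: kinetic enolisation at the methyl group (KN(SiMe3)2, THF, −78 °C) and trapping with PhNTf2 should give the enol triflate 1-[(2S,3S)-5-(1-ethoxyethenyl)-6-methoxy-3-(4,4,5,5-tetramethyl-1,3,2-dioxaborolan-2-yl)-2,3-dihydro-1-benzofuran-2-yl]ethenyl trifluoromethanesulfonate F6. Negishi coupling with MeZnCl (Pd(PPh3)4, THF, rt) then replaces the triflate by methyl, which builds the isopropenyl group by C–C coupling instead of carbonyl olefination and gives 10; 10 is hydrolysed to 11 as in step 4.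

3. Step 11.
   - What may go wrong: acylation without a nucleophilic catalyst may be slow, and prolonged heating may ionise the electron-rich benzylic C3–O bond with aromatisation to the benzofuran; if DMAP is added to compensate, Z to E isomerisation and allylic transposition of the acetate may follow.
   - Fallback, setting out from 16 and 12 and coming back at 21: the allylic oxygen is carried as a silyl ether, which is no leaving group, so a catalysed low-temperature coupling becomes possible.
     - Silylation of 16 (TBSCl, imidazole, DMF) should give methyl (2Z)-2-{[(tert-butyldimethylsilyl)oxy]methyl}but-2-enoate F7.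
     - LiOH (THF/H2O, rt) should give (2Z)-2-{[(tert-butyldimethylsilyl)oxy]methyl}but-2-enoic acid F8.
     - Steglich coupling with 12 (DCC, catalytic DMAP, CH2Cl2, 0 °C) should give (2R,3S)-5-acetyl-6-methoxy-2-(prop-1-en-2-yl)-2,3-dihydro-1-benzofuran-3-yl (2Z)-2-{[(tert-butyldimethylsilyl)oxy]methyl}but-2-enoate F9.
     - Pyridine-buffered HF·pyridine (THF, 0 °C) should give (2R,3S)-5-acetyl-6-methoxy-2-(prop-1-en-2-yl)-2,3-dihydro-1-benzofuran-3-yl (2Z)-2-(hydroxymethyl)but-2-enoate F10, and Ac2O/pyridine then gives 21.

**Further compounds**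

F1 | step 2 | 5-bromo-2-[(tert-butyldimethylsilyl)oxy]-4-methoxybenzaldehyde | O=Cc1cc(Br)c(OC)cc1O[Si](C)(C)C(C)(C)C
F2 | step 2 | tert-butyl{4-bromo-5-methoxy-2-[(1E)-3-methylbuta-1,3-dien-1-yl]phenoxy}dimethylsilane | CC(=C)/C=C/c1cc(Br)c(OC)cc1O[Si](C)(C)C(C)(C)C
F3 | step 2 | (2S,3S)-2-{5-bromo-2-[(tert-butyldimethylsilyl)oxy]-4-methoxyphenyl}-3-(prop-1-en-2-yl)oxirane | CC(=C)[C@@H]1O[C@H]1c2cc(Br)c(OC)cc2O[Si](C)(C)C(C)(C)C
F4 | step 2 | (2R,3S)-5-bromo-6-methoxy-2-(prop-1-en-2-yl)-2,3-dihydro-1-benzofuran-3-ol | C=C(C)[C@H]1Oc2cc(OC)c(Br)cc2[C@@H]1O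
F5 | step 2 | (2R,3S)-5-(1-ethoxyethenyl)-6-methoxy-2-(prop-1-en-2-yl)-2,3-dihydro-1-benzofuran-3-ol | C=C(C)[C@H]1Oc2cc(OC)c(C(=C)OCC)cc2[C@@H]1O
F6 | step 4 | 1-[(2S,3S)-5-(1-ethoxyethenyl)-6-methoxy-3-(4,4,5,5-tetramethyl-1,3,2-dioxaborolan-2-yl)-2,3-dihydro-1-benzofuran-2-yl]ethenyl trifluoromethanesulfonate | C=C(OS(=O)(=O)C(F)(F)F)[C@H]1Oc2cc(OC)c(C(=C)OCC)cc2[C@@H]1B3OC(C)(C)C(C)(C)O3
F7 | step 11 | methyl (2Z)-2-{[(tert-butyldimethylsilyl)oxy]methyl}but-2-enoate | C/C=C(/CO[Si](C)(C)C(C)(C)C)C(=O)OC
F8 | step 11 | (2Z)-2-{[(tert-butyldimethylsilyl)oxy]methyl}but-2-enoic acid | C/C=C(/CO[Si](C)(C)C(C)(C)C)C(=O)O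
F9 | step 11 | (2R,3S)-5-acetyl-6-methoxy-2-(prop-1-en-2-yl)-2,3-dihydro-1-benzofuran-3-yl (2Z)-2-{[(tert-butyldimethylsilyl)oxy]methyl}but-2-enoate | C=C(C)[C@H]1Oc2cc(OC)c(C(C)=O)cc2[C@@H]1OC(=O)/C(=C\C)CO[Si](C)(C)C(C)(C)C
F10 | step 11 | (2R,3S)-5-acetyl-6-methoxy-2-(prop-1-en-2-yl)-2,3-dihydro-1-benzofuran-3-yl (2Z)-2-(hydroxymethyl)but-2-enoate | C=C(C)[C@H]1Oc2cc(OC)c(C(C)=O)cc2[C@@H]1OC(=O)/C(=C\C)CO
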